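Its constants belong to no real substance, and the outcome is calculated.

- The amounts are lopsided: 2.0 µM of free catalyst stands against 2.0 mM of each mirror-image substrate, while 2.40 mM of solid reagent reaches the solution at a finite pace, so we watch how far the free catalyst carries the conversion.

left-handed substrate 2.0 mM; solid reagent 2.40 mM; free catalyst 2.0 µM; right-handed substrate 2.0 mM

    partner + free catalyst + left-handed substrate → free catalyst + left-handed product (k1 = 5.2 × 10⁷ M⁻² s⁻¹)
    partner + free catalyst + right-handed substrate → free catalyst + right-handed product (k2 = 1.4 × 10⁷ M⁻² s⁻¹)
    solid reagent ⇌ partner, rate k3*(cs3 - [partner]) while solid is left; crystals form when [partner] > cs3 (cs3 = 1.4 mM, k3 = 0.19 s⁻¹)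
    free catalyst → spent catalyst (k4 = 0.066 s⁻¹)

* the form that holds most of the catalyst when 30% of the left-handed substrate and right-handed substrate together are converted (spent catalyst / free catalyst)
* its share of the catalyst then
* apparent order in free catalyst when 30% of the left-handed substrate and right-handed substrate together are converted (percent change of the rate of making left-handed product for one percent more free catalyst charged)
* factor on the rate of making left-handed product when 30% of the left-handed substrate and right-handed substrate together are converted if free catalyst is charged twice over

- By our reckoning, free catalyst has a mean life of 15.2 s, and once we know the time, its decay gives the spent share.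
- At the start, partner climbs from zero, while the fresh catalyst and both substrates consume it with a coefficient of 0.264 s⁻¹, more than the dissolution coefficient of 0.19 s⁻¹. The knee comes after about 2.20 s, well inside the catalyst's life, and with fresh catalyst and full substrates, dissolving balances use at 0.586 mM.
- At the far end, we hold partner at that level and give the catalyst its full life. The catalyst's reach, the natural logarithm of the fall in left-handed substrate over the whole decay of the catalyst, is then 0.923.
- That leaves 39.7% of the left-handed substrate and 78.0% of the right-handed. Conversion levels off near 41.1%, below the 60.0% allowed by the solid reagent, the limiting reagent.
- Joining the ends with the mean of the two constants, the asked conversion uses 60.9% of the reach. In this reckoning, that fraction is also the spent share, above the free share, and the conversion is reached at 14.3 s.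
- With twice the charge, partner balances at 0.370 mM, and the same reckoning gives a rate factor of 1.68.
- The forecast gives spent catalyst at 63%, order 0.95 and factor 1.85, above ours, holding that “these two effects nearly cancel, leaving the rate nearly first order in charged catalyst”.
- The flask gives spent catalyst at 63.9%, order 1.3 and factor 1.91, while the forecast's order is what a rate in proportion to everything gives. At 8.00 s, the flask held 0.729 mM of partner. After 80.0 s, with 0.509% of the catalyst still free, 35% of the charged left-handed substrate remained, so the reach read there is 1.06 against our 0.923, which corresponds to a partner level, averaged over the catalyst's decay, of 0.675 mM.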